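## Retrosynthetic overview

1. Feature used: in ring C of the flavanonol half, O1-C2H(4-hydroxyphenyl) is a 4-oxybenzyl ether of the ring A phenol at C8a. C4(=O)-C3 is an acyl side chain on the neighbouring ring A carbon C4a, so ring C lacks only the C2-C3 bond that joins the two stereocentres.
2. Key disconnection C2-C3: a rhodium carbene at C3, made from a diazomethyl ketone, inserts enantioselectively into one of the two enantiotopic O-CH2-aryl hydrogens. This closes ring C and sets C2. The 3-OH is then added anti to the C2 aryl group (silyl enol ether, Rubottom oxidation), and all ethers are cleaved last.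
3. The diazoketone comes from the methyl ketone by detrifluoroacetylative diazo transfer. The methyl ketone comes from a Suzuki coupling (C8-C3' biaryl bond) of an iodinated, O-differentiated phloroacetophenone with a flavone 3'-boronate.
4. Both ring A units derive from phloroacetophenone through one common dibenzyl ether. O5 of the flavanonol half carries methyl, so the second ortho ether offers the carbene only primary C-H bonds.
5. Ring order: flavone pyranone ring first (Claisen condensation, cyclodehydration), then the biaryl bond, and ring C of the flavanonol half last.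

Key step: step 12

Remark on names: flavonoid numbering is used, and plain locants (O1, C2, C3, C4, C4a, C5 to C8, C8a, rings A and C) belong to the flavanone/flavanonol half. "Fl" is the 5,7,4'-tris(benzyloxy)flavon-3'-yl group, bound through the ring B carbon ortho to its 4'-benzyloxy group.

Assumption on the axis: the C8-C3' biaryl axis has three ortho substituents and is drawn without configuration in the target, so it is treated as rotating freely enough that protected intermediates are rotamers, not separate stereoisomers.

Remark on the catalyst: the enantiomer of the prolinate catalyst is chosen to deliver the 2S product. Both hands of Rh2(DOSP)4 are equally available.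

## Route

Step 1
Reactants: 1 2,4,6-trihydroxyacetophenone (phloroacetophenone)
Product: 2 2,4-bis(benzyloxy)-6-hydroxyacetophenone
Conditions: BnBr (2.1 equiv), K2CO3, DMF, 23 to 60 °C
Reagents that add atoms: benzyl bromide, BrCc1ccccc1
Why: Williamson etherification under carbonate conditions stops at the dibenzyl ether, because the last ortho hydroxyl is hydrogen-bonded to the acetyl carbonyl and is far less nucleophilic than the para and the first ortho phenoxide.

Step 2
Reactants: 3 methyl 4-hydroxy-3-iodobenzoate
Product: 4 methyl 4-(benzyloxy)-3-iodobenzoate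
Conditions: BnBr, K2CO3, DMF, 23 °C
Reagents that add atoms: benzyl bromide, BrCc1ccccc1
Why: Williamson etherification of the only phenol, with ester and aryl iodide inert to K2CO3.

Step 3
Reactants: 2 2,4-bis(benzyloxy)-6-hydroxyacetophenone; 4 methyl 4-(benzyloxy)-3-iodobenzoate
Product: 5 1-[2,4-bis(benzyloxy)-6-hydroxyphenyl]-3-[4-(benzyloxy)-3-iodophenyl]propane-1,3-dione
Conditions: NaH (4 equiv), THF, 65 °C; then 1 M HCl
Reagents that add atoms: none
Why: Crossed Claisen condensation, in which the phenoxide-enolate dianion of 2 is acylated on carbon by the non-enolisable ester 4 and deprotonation of the beta-diketone pulls the equilibrium over, the usual entry to flavone precursors from 2-hydroxyacetophenones and methyl benzoates.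

Step 4
Reactants: 5 the beta-diketone
Product: 6 5,7,4'-tris(benzyloxy)-3'-iodoflavone
Conditions: NaOAc, AcOH, 100 °C
Reagents that add atoms: none
Why: Cyclodehydration of a 2-hydroxyphenyl beta-diketone (last stage of a Baker-Venkataraman type flavone synthesis), in which the phenol adds to the aroyl carbonyl and loss of water gives the gamma-pyrone, while acetate-buffered acetic acid is too weak to cleave the benzyl ethers.

Step 5
Reactants: 6 5,7,4'-tris(benzyloxy)-3'-iodoflavone
Product: 7 5,7,4'-tris(benzyloxy)flavone-3'-boronic acid pinacol ester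
Conditions: B2pin2, PdCl2(dppf) (5 mol %), KOAc, 1,4-dioxane, 90 °C
Reagents that add atoms: bis(pinacolato)diboron, CC1(C)OB(OC1(C)C)B1OC(C)(C)C(C)(C)O1
Why: Miyaura borylation by oxidative addition of zerovalent palladium into the C-I bond, acetate-assisted transmetalation with the diboron reagent and reductive elimination, with KOAc too weak a base to start homocoupling.

Step 6
Reactants: 2 2,4-bis(benzyloxy)-6-hydroxyacetophenone
Product: 8 2,4-bis(benzyloxy)-6-methoxyacetophenone
Conditions: MeI (3 equiv), K2CO3, DMF, 40 °C
Reagents that add atoms: iodomethane, CI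
Why: Williamson methylation, since in DMF with excess iodomethane even the chelated phenol is alkylated and no other acidic site competes under carbonate.

Step 7
Reactants: 8 2,4-bis(benzyloxy)-6-methoxyacetophenone
Product: 9 4-(benzyloxy)-2-hydroxy-6-methoxyacetophenone
Conditions: MgBr2·OEt2 (2 equiv), toluene-Et2O, 75 °C; then 1 M HCl
Reagents that add atoms: none
Why: Chelation-controlled ether cleavage, in which magnesium binds between the ketone oxygen and an ortho ether oxygen and bromide attacks the benzylic carbon much faster than a methyl carbon, whereas the para benzyl ether cannot chelate and stays.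

Step 8
Reactants: 9 4-(benzyloxy)-2-hydroxy-6-methoxyacetophenone
Product: 10 4-(benzyloxy)-2-hydroxy-3-iodo-6-methoxyacetophenone
Conditions: I2 (0.4 equiv), HIO3 (0.2 equiv), EtOH-H2O, 30 °C
Reagents that add atoms: iodine, [I][I]; iodic acid, OI(=O)=O
Why: Electrophilic aromatic iodination with HIO3 as oxidant, which on 2-hydroxy-4,6-dialkoxyacetophenones goes to C3, ortho to the free phenol and para to the 6-alkoxy group, the carbon that becomes C8.

Step 9
Reactants: 10 4-(benzyloxy)-2-hydroxy-3-iodo-6-methoxyacetophenone; 11 4-(benzyloxy)benzyl chloride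
Product: 12 4-(benzyloxy)-2-[4-(benzyloxy)benzyloxy]-3-iodo-6-methoxyacetophenone
Conditions: K2CO3, DMF, 50 °C
Reagents that add atoms: none
Why: Williamson etherification with a very reactive 4-alkoxybenzyl chloride, which fixes the future O1-C2 bond and places the CH2 group next to the acetyl group, K2CO3 being too weak to bring the ketone enolate into play.

Step 10
Reactants: 12 the aryl iodide; 7 the flavone 3'-boronate
Product: 13 4-(benzyloxy)-2-[4-(benzyloxy)benzyloxy]-6-methoxy-3-Fl-acetophenone
Conditions: Pd(OAc)2 (5 mol %), SPhos (10 mol %), K3PO4, toluene-H2O 10:1, 90 °C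
Reagents that add atoms: none
Why: Suzuki-Miyaura coupling with the bulky, electron-rich biarylphosphine SPhos, which is suited to aryl halides with two ortho substituents and ortho-substituted boronates, while ketone, flavone and all ethers tolerate aqueous phosphate.

Step 11
Reactants: 13 the biaryl methyl ketone
Product: 15 2-diazo-1-{4-(benzyloxy)-2-[4-(benzyloxy)benzyloxy]-6-methoxy-3-Fl-phenyl}ethanone (diazomethyl ketone), via trifluoroacetyl diketone 14 (not isolated)
Conditions: LiN(SiMe3)2, THF, -78 °C; CF3CO2CH2CF3, -78 °C; cold 0.5 M HCl wash; then MsN3, Et3N, H2O (1 equiv), MeCN, 23 °C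
Reagents that add atoms: methanesulfonyl azide, CS(=O)(=O)N=[N+]=[N-]; 2,2,2-trifluoroethyl trifluoroacetate (its CF3CO group stays only in 14), O=C(OCC(F)(F)F)C(F)(F)F
Why: Detrifluoroacetylative diazo transfer, in which the kinetic lithium enolate of the methyl ketone (the only enolisable position of 13) is trifluoroacetylated to activate the CH2 group, the sulfonyl azide transfers N2 to the diketone and the trifluoroacetyl group leaves on the sulfonamide nitrogen.

Step 12
Reactants: 15 the diazomethyl ketone
Product: 16 (2S)-7-(benzyloxy)-2-[4-(benzyloxy)phenyl]-5-methoxy-8-Fl-chroman-4-one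
Conditions: Rh2(DOSP)4 (2 mol %, the enantiomer that delivers 2S), 4 Å MS, CH2Cl2, 0 to 23 °C, 15 added by syringe pump over 3 h
Reagents that add atoms: none
Why: The dirhodium core takes up the diazo carbon of 15 at an axial site, nitrogen leaves, and the electrophilic rhodium carbene at C3 engages one O-CH2-aryl C-H bond in a concerted but asynchronous three-centre transition state with hydride-like transfer to C3, so that C2-C3 forms as the metal departs. The closest known reaction type is the chiral dirhodium prolinate catalysed C-H insertion of 2-(alkoxy)aryl alpha-diazoketones, benzyl ethers included, which gives 2-substituted chroman-4-ones. Ring C closes by 1,6-insertion through a six-membered cyclic array of C3, C4, C4a, C8a, O1 and C2, and no smaller ring can form by insertion because the atom in the 1,5-position is oxygen. C2 is the only new stereocentre and is set by the catalyst alone, whose arylsulfonylprolinate pocket tells apart the two enantiotopic hydrogens of the CH2 group. The step needs chemoselectivity over attack on the O1 lone pair (five-membered oxonium ylide, then Stevens 1,2-shift) and site selectivity over the O5 ether: the first rests on a secondary C-H bond activated by the ether oxygen as well as by the para-oxygenated aryl ring, on an aryl ether oxygen of low basicity and on a rhodium carboxylate instead of a copper catalyst, the second on O5 bearing only strong primary methyl C-H bonds. Slow addition at high dilution keeps carbene dimerisation and intermolecular capture by the flavone carbonyl in check.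

Step 13
Reactants: 16 the (2S)-flavanone
Product: 17 (2S)-7-(benzyloxy)-2-[4-(benzyloxy)phenyl]-5-methoxy-8-Fl-4-(trimethylsilyloxy)-2H-chromene
Conditions: TMSOTf (3 equiv), Et3N (5 equiv), CH2Cl2, 0 °C; cold aq. NaHCO3 work-up, used without chromatography
Reagents that add atoms: trimethylsilyl trifluoromethanesulfonate, C[Si](C)(C)OS(=O)(=O)C(F)(F)F
Why: Soft enolisation, in which the silyl triflate activates the C4 carbonyl and triethylamine removes a C3 proton, so no free enolate is present that could expel the O1 phenoxide (retro-oxa-Michael) and C2 keeps its configuration, while silylation of the flavone carbonyl is reversible and is undone on work-up.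

Step 14
Reactants: 17 the silyl enol ether
Product: 20 (2R,3R)-7-(benzyloxy)-2-[4-(benzyloxy)phenyl]-3-hydroxy-5-methoxy-8-Fl-chroman-4-one, via siloxy epoxide 18 (not isolated), via 3-O-trimethylsilyl ketone 19 (not isolated)
Conditions: mCPBA (1.1 equiv), CH2Cl2, -20 to 0 °C; then 1 M HCl, THF, 0 °C
Reagents that add atoms: 3-chloroperoxybenzoic acid, OOC(=O)c1cccc(Cl)c1
Why: Rubottom oxidation, in which the peracid epoxidises the electron-rich C3=C4 enol ether bond on the face opposite the C2 aryl group, the siloxy epoxide opens with 1,4-silyl shift to the 3-silyloxy ketone and acid frees the alcohol, so C3 is set R and trans to C2 by substrate control (the C2 descriptor changes from S to R by priority only), the trans isomer also being the thermodynamic one and the electron-poor flavone double bond being left alone.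

Step 15
Reactants: 20 the protected (2R,3R)-flavanonol
Product: 21 target, (2R,3R)-3,5,7-trihydroxy-2-(4-hydroxyphenyl)-8-[5-(5,7-dihydroxy-4-oxo-4H-chromen-2-yl)-2-hydroxyphenyl]chroman-4-one
Conditions: BCl3 (15 equiv), C6HMe5 (15 equiv), CH2Cl2, -78 °C, then 0 °C; H2O-THF quench
Reagents that add atoms: none
Why: Lewis acid ether cleavage with a non-basic cation scavenger, in which BCl3 ionises the five aryl benzyl ethers at low temperature and pentamethylbenzene traps the benzyl cations by Friedel-Crafts alkylation, on warming the boron chelate between the C4 carbonyl oxygen and O5 lets chloride cleave the peri methyl ether, and O1-C2 should hold because O1 is the vinylogous ester oxygen of the boron-bound carbonyl and C2 sits beside the electron-poor C3 carbinol and an aryl ring whose oxygen is tied to boron.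

## Compound list

1 | 2,4,6-trihydroxyacetophenone | CC(=O)c1c(O)cc(O)cc1O | starting material
2 | 2,4-bis(benzyloxy)-6-hydroxyacetophenone | CC(=O)c1c(O)cc(OCc2ccccc2)cc1OCc1ccccc1 | intermediate
3 | methyl 4-hydroxy-3-iodobenzoate | COC(=O)c1ccc(O)c(I)c1 | starting material
4 | methyl 4-(benzyloxy)-3-iodobenzoate | COC(=O)c1ccc(OCc2ccccc2)c(I)c1 | intermediate
5 | 1-[2,4-bis(benzyloxy)-6-hydroxyphenyl]-3-[4-(benzyloxy)-3-iodophenyl]propane-1,3-dione | O=C(CC(=O)c1ccc(OCc2ccccc2)c(I)c1)c1c(O)cc(OCc2ccccc2)cc1OCc1ccccc1 | intermediate
6 | 5,7,4'-tris(benzyloxy)-3'-iodoflavone | O=c1cc(-c2ccc(OCc3ccccc3)c(I)c2)oc2cc(OCc3ccccc3)cc(OCc3ccccc3)c12 | intermediate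
7 | 5,7,4'-tris(benzyloxy)flavone-3'-boronic acid pinacol ester | CC1(C)OB(OC1(C)C)c1cc(-c2cc(=O)c3c(OCc4ccccc4)cc(OCc4ccccc4)cc3o2)ccc1OCc1ccccc1 | intermediate
8 | 2,4-bis(benzyloxy)-6-methoxyacetophenone | CC(=O)c1c(OC)cc(OCc2ccccc2)cc1OCc1ccccc1 | intermediate
9 | 4-(benzyloxy)-2-hydroxy-6-methoxyacetophenone | CC(=O)c1c(O)cc(OCc2ccccc2)cc1OC | intermediate
10 | 4-(benzyloxy)-2-hydroxy-3-iodo-6-methoxyacetophenone | CC(=O)c1c(OC)cc(OCc2ccccc2)c(I)c1O | intermediate
11 | 4-(benzyloxy)benzyl chloride | ClCc1ccc(OCc2ccccc2)cc1 | starting material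
12 | 4-(benzyloxy)-2-[4-(benzyloxy)benzyloxy]-3-iodo-6-methoxyacetophenone | CC(=O)c1c(OC)cc(OCc2ccccc2)c(I)c1OCc1ccc(OCc2ccccc2)cc1 | intermediate
13 | 4-(benzyloxy)-2-[4-(benzyloxy)benzyloxy]-6-methoxy-3-Fl-acetophenone | CC(=O)c1c(OC)cc(OCc2ccccc2)c(-c2cc(-c3cc(=O)c4c(OCc5ccccc5)cc(OCc5ccccc5)cc4o3)ccc2OCc2ccccc2)c1OCc1ccc(OCc2ccccc2)cc1 | intermediate
14 | trifluoroacetyl diketone (4,4,4-trifluoro-1-arylbutane-1,3-dione of 13) | O=C(CC(=O)C(F)(F)F)c1c(OC)cc(OCc2ccccc2)c(-c2cc(-c3cc(=O)c4c(OCc5ccccc5)cc(OCc5ccccc5)cc4o3)ccc2OCc2ccccc2)c1OCc1ccc(OCc2ccccc2)cc1 | intermediate (not isolated)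
15 | diazomethyl ketone, key-step precursor | [N-]=[N+]=CC(=O)c1c(OC)cc(OCc2ccccc2)c(-c2cc(-c3cc(=O)c4c(OCc5ccccc5)cc(OCc5ccccc5)cc4o3)ccc2OCc2ccccc2)c1OCc1ccc(OCc2ccccc2)cc1 | intermediate
16 | (2S)-7-(benzyloxy)-2-[4-(benzyloxy)phenyl]-5-methoxy-8-Fl-chroman-4-one, key-step product | O=C1c2c(OC)cc(OCc3ccccc3)c(-c3cc(-c4cc(=O)c5c(OCc6ccccc6)cc(OCc6ccccc6)cc5o4)ccc3OCc3ccccc3)c2O[C@H](c2ccc(OCc3ccccc3)cc2)C1 | intermediate
17 | (2S)-4-(trimethylsilyloxy)-2H-chromene (silyl enol ether of 16) | C[Si](C)(C)OC1=C[C@@H](c2ccc(OCc3ccccc3)cc2)Oc2c1c(OC)cc(OCc1ccccc1)c2-c1cc(-c2cc(=O)c3c(OCc4ccccc4)cc(OCc4ccccc4)cc3o2)ccc1OCc1ccccc1 | intermediate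
18 | siloxy epoxide (3,4-epoxide of 17, oxygen anti to the C2 aryl group) | C[Si](C)(C)O[C@@]12O[C@@H]1[C@@H](c1ccc(OCc3ccccc3)cc1)Oc1c2c(OC)cc(OCc2ccccc2)c1-c1cc(-c2cc(=O)c3c(OCc4ccccc4)cc(OCc4ccccc4)cc3o2)ccc1OCc1ccccc1 | intermediate (not isolated)
19 | 3-O-trimethylsilyl ketone, (2R,3R) | O=C1c2c(OC)cc(OCc3ccccc3)c(-c3cc(-c4cc(=O)c5c(OCc6ccccc6)cc(OCc6ccccc6)cc5o4)ccc3OCc3ccccc3)c2O[C@H](c2ccc(OCc3ccccc3)cc2)[C@H]1O[Si](C)(C)C | intermediate (not isolated)
20 | (2R,3R)-7-(benzyloxy)-2-[4-(benzyloxy)phenyl]-3-hydroxy-5-methoxy-8-Fl-chroman-4-one | O=C1c2c(OC)cc(OCc3ccccc3)c(-c3cc(-c4cc(=O)c5c(OCc6ccccc6)cc(OCc6ccccc6)cc5o4)ccc3OCc3ccccc3)c2O[C@H](c2ccc(OCc3ccccc3)cc2)[C@H]1O | intermediate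
21 | CNP0374521.1, (2R,3R)-flavanonol-flavone dimer | O=C1c2c(O)cc(O)c(-c3cc(-c4cc(=O)c5c(O)cc(O)cc5o4)ccc3O)c2O[C@H](c2ccc(O)cc2)[C@H]1O | target

## Step count

Total step count: 15.
Longest linear sequence: 11 steps (1, 6, 7, 8, 9, 10, 11, 12, 13, 14, 15).

## Steps most likely to fail

**Step 12.**
- What may go wrong: the ether oxygen is flanked on both sides and is therefore twisted partly out of conjugation with ring A. The carbene may be captured by its lone pair, after which the stabilised benzyl group shifts 1,2. An acceptor-only carbene may also discriminate the two enantiotopic hydrogens only modestly.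
- Fallback: it sets out from 10 and 7 and builds ring C before the C2-aryl bond.
  - Suzuki coupling under the conditions of step 10 would give the free-phenol biaryl ketone F1.
  - Condensation with N,N-dimethylformamide dimethyl acetal in hot toluene would give the enaminone F2.
  - Dilute HCl in CH2Cl2 would close this to the 2-unsubstituted chromone F3.
  - Asymmetric rhodium-catalysed 1,4-addition of 4-(benzyloxy)phenylboronic acid follows ([Rh(OH)(cod)]2 with an electron-poor chiral bisphosphine of the MeO-BIPHEP family, ligand antipode chosen for 2S, toluene, 23 °C). This is an established way from chromones to enantioenriched flavanones.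
  - The addition leaves the beta,beta-disubstituted flavone enone alone and comes back to the route at 16.

**Step 13.**
- What may go wrong: ring C may open by a retro-oxa-Michael process under the combined action of silyl triflate and amine, which erodes the C2 configuration. The flavone carbonyl also consumes silylating agent, so enolisation may stay incomplete.
- Fallback: it sets out from 16 and avoids both the Lewis acid and the silyl enol ether.
  - Kinetic deprotonation with LiN(SiMe3)2 in THF at -78 °C gives the lithium enolate F4.
  - This is oxidised in the same flask by 2-(phenylsulfonyl)-3-phenyloxaziridine on the face anti to the C2 aryl group.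
  - Low-temperature lithium enolates of flavanones are known to be hydroxylated to trans-3-hydroxyflavanones without ring opening.
  - After an NH4Cl quench the sequence comes back at 20 and bypasses 17 to 19.

**Step 15.**
- What may go wrong: the O1-C2 bond is itself a 4-oxybenzylic aryl ether. It may ionise, and the cation may be captured irreversibly by the scavenger. Cleavage of the 5-methyl ether may also be incomplete at the temperature the flavanonol tolerates.
- Fallback: it sets out from 20 and replaces cation chemistry by hydrogenolysis.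
  - H2 (1 atm) over palladium on carbon in THF-MeOH removes the five benzyl groups, as is usual for benzylated flavones and dihydroflavonols, and gives the 5-O-methyl ether of the target F5.
  - Chelation-controlled demethylation with MgI2·OEt2 in THF at 50 °C is known for 5-methoxyflavanones that carry free phenols, and it comes back at 21.
  - Any epimerisation at C2 would be corrected towards the trans isomer because C3 stays fixed.

## Further compounds

F1 | step 12 | free-phenol biaryl ketone, 4-(benzyloxy)-2-hydroxy-6-methoxy-3-Fl-acetophenone | CC(=O)c1c(OC)cc(OCc2ccccc2)c(-c2cc(-c3cc(=O)c4c(OCc5ccccc5)cc(OCc5ccccc5)cc4o3)ccc2OCc2ccccc2)c1O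
F2 | step 12 | enaminone, (E)-3-(dimethylamino)-1-aryl-prop-2-en-1-one of F1 | CN(C)/C=C/C(=O)c1c(OC)cc(OCc2ccccc2)c(-c2cc(-c3cc(=O)c4c(OCc5ccccc5)cc(OCc5ccccc5)cc4o3)ccc2OCc2ccccc2)c1O
F3 | step 12 | 2-unsubstituted chromone, 7-(benzyloxy)-5-methoxy-8-Fl-4H-chromen-4-one | O=c1ccoc2c1c(OC)cc(OCc1ccccc1)c2-c1cc(-c2cc(=O)c3c(OCc4ccccc4)cc(OCc4ccccc4)cc3o2)ccc1OCc1ccccc1
F4 | step 13 | lithium enolate of 16 | [Li+].[O-]C1=C[C@@H](c2ccc(OCc3ccccc3)cc2)Oc2c1c(OC)cc(OCc1ccccc1)c2-c1cc(-c2cc(=O)c3c(OCc4ccccc4)cc(OCc4ccccc4)cc3o2)ccc1OCc1ccccc1
F5 | step 15 | 5-O-methyl ether of the target, (2R,3R) | O=C1c2c(OC)cc(O)c(-c3cc(-c4cc(=O)c5c(O)cc(O)cc5o4)ccc3O)c2O[C@H](c2ccc(O)cc2)[C@H]1O
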